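**Plan**

1. Retrosynthesis: the O-protecting groups come off last. Before that, the O–CH3 bond of the flavone 4'-methoxy group is cut, then the biaryl bond between C8 of isoflavone ring A and C3' of flavone ring B (as a C–H/C–H union), then O1–C2 and C2–C3 of the flavone pyranone ring C. The isoflavone half is bought intact as biochanin A.
2. Enabling feature: C8 is the C–H between the ring oxygen O1 and O7, and para to O5, of a phloroglucinol-type ring A, so it is that ring's most nucleophilic carbon. C3' lies ortho to the C4' oxygen of ring B, so a free 4'-phenol oxidised at an anode is electrophilic at that carbon. Neither partner needs a halide or boron.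
3. Helpers: isopropyl ethers keep isoflavone ring A nucleophilic and shield C6. Acetates switch off flavone ring A. The free 4'-OH steers the coupling and then becomes the methoxy group. All helpers are removed at the end.
4. Forward order: biochanin A is etherified; flavone ring C is closed by a Baker–Venkataraman-type acylation and cyclodehydration; ring A is acetylated and the 4'-OH freed; anodic cross-coupling joins the halves; then O-methylation, deacetylation and deisopropylation.
5. Stereochemistry: the target has no stereocentre. The tri-ortho-substituted biaryl axis is drawn without configuration and is taken as not configurationally defined, so nothing has to be set.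

Key step: step 5

**Step 1**
Reactants: 1 biochanin A (5,7-dihydroxy-3-(4-methoxyphenyl)-4H-chromen-4-one)
Product: 2 5,7-di-O-isopropylbiochanin A (5,7-diisopropoxy-3-(4-methoxyphenyl)-4H-chromen-4-one)
Conditions: 2-bromopropane (6 equiv), Cs2CO3 (4 equiv), DMF, 70 °C
Reagents that add atoms: 2-bromopropane, CC(C)Br
Why: Williamson etherification should alkylate the acidic 7-OH first and then, with excess halide and caesium carbonate in DMF, the hydrogen-bonded 5-OH.

**Step 2**
Reactants: 3 2',4',6'-trihydroxyacetophenone (anhydrous); 4 4-(benzyloxy)benzoyl chloride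
Product: 6 4'-O-benzylapigenin (2-[4-(benzyloxy)phenyl]-5,7-dihydroxy-4H-chromen-4-one), via beta-diketone 5 (not isolated)
Conditions: LiN(SiMe3)2 (4.2 equiv), THF, −78 → −10 °C; then 4, −78 °C → rt; aq. HCl; then AcOH, H2SO4 (cat.), 95 °C
Reagents that add atoms: none
Why: The lithium tetra-anion of 3 should be acylated at its enolate carbon by 4 (Claisen-type acylation as in a direct Baker–Venkataraman synthesis), and the 1,3-diketone should cyclodehydrate under acid to close pyranone ring C, the benzyl aryl ether surviving both stages.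

**Step 3**
Reactants: 6 4'-O-benzylapigenin
Product: 7 4'-O-benzyl-5,7-di-O-acetylapigenin (2-[4-(benzyloxy)phenyl]-4-oxo-4H-chromene-5,7-diyl diacetate)
Conditions: Ac2O, pyridine, 4-(dimethylamino)pyridine (cat.), rt → 50 °C
Reagents that add atoms: acetic anhydride, CC(=O)OC(C)=O
Why: Acylation under nucleophilic catalysis should esterify both phenols, including the hydrogen-bonded 5-OH, and the two acetates make flavone ring A electron-poor for the key step.

**Step 4**
Reactants: 7 4'-O-benzyl-5,7-di-O-acetylapigenin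
Product: 8 5,7-di-O-acetylapigenin (2-(4-hydroxyphenyl)-4-oxo-4H-chromene-5,7-diyl diacetate)
Conditions: H2 (1 atm), Pd/C (10 wt%), EtOAc/THF, rt
Reagents that add atoms: none
Why: Hydrogenolysis of the benzyl aryl ether over palladium on carbon should free the 4'-OH, while the aryl acetates stay and the chromone C2=C3 bond is reduced far more slowly.

**Step 5**
Reactants: 2 5,7-di-O-isopropylbiochanin A (3 equiv, excess to be recovered); 8 5,7-di-O-acetylapigenin
Product: 9 2-{3-[5,7-diisopropoxy-3-(4-methoxyphenyl)-4-oxo-4H-chromen-8-yl]-4-hydroxyphenyl}-4-oxo-4H-chromene-5,7-diyl diacetate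
Conditions: undivided cell, boron-doped diamond anode and cathode, Bu3NMe O3SOMe (0.1 M), HFIP, 40 °C, constant current (about 5 mA cm−2, 2.2 F per mol of 8)
Reagents that add atoms: none
Why: Anodic one-electron oxidation of the only free phenol, the ring-B 4'-OH of 8, should give an HFIP-solvated phenoxyl radical whose ortho carbon C3' is attacked by the most nucleophilic C–H present, C8 of ring A of 2 (between O1 and the 7-isopropoxy group, para to the 5-isopropoxy group); loss of a second electron and two protons rearomatises both rings while protons are reduced to H2 at the cathode. The closest known reaction type is the anodic dehydrogenative phenol–arene cross-coupling at boron-doped diamond in fluorinated alcohols, which joins 4-substituted phenols ortho to OH with 1,3,5-trialkoxybenzenes. The step closes no ring and creates no stereocentre. Cross-coupling over homo-coupling is secured by the acetates, which make ring A of 8 neither oxidisable nor nucleophilic, by the absence of a free OH in 2, and by the excess of 2; C8 over C6 is secured by the two isopropoxy groups that flank C6. Attack at C3' rather than at the chromone C3 or at oxygen is expected from the spin density ortho to oxygen and the rearomatisation available there in HFIP, and the second ortho position C5' is protected by the hindered, twisted product phenol and by stopping near 2 F per mol.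

**Step 6**
Reactants: 9 the coupled biaryl phenol
Product: 10 2-{3-[5,7-diisopropoxy-3-(4-methoxyphenyl)-4-oxo-4H-chromen-8-yl]-4-methoxyphenyl}-4-oxo-4H-chromene-5,7-diyl diacetate
Conditions: Me3SiCHN2 (1.5 equiv), i-Pr2NEt (cat.), MeCN/MeOH (9:1), rt
Reagents that add atoms: trimethylsilyldiazomethane, C[Si](C)(C)C=[N+]=[N-]
Why: The acidic 4'-phenol, the only free OH, should protonate the diazo reagent and be O-methylated by the methyldiazonium ion released by methanol, a neutral methylation that leaves the aryl acetates untouched.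

**Step 7**
Reactants: 10 the methyl ether diacetate
Product: 11 8-[5-(5,7-dihydroxy-4-oxo-4H-chromen-2-yl)-2-methoxyphenyl]-5,7-diisopropoxy-3-(4-methoxyphenyl)-4H-chromen-4-one
Conditions: K2CO3 (3 equiv), MeOH/THF (1:1), 0 °C → rt; then dilute aq. HCl
Reagents that add atoms: none
Why: Base-mediated methanolysis (transesterification) of the two aryl acetates should be fast at or below room temperature and should not touch the alkyl aryl ethers or the chromone rings.

**Step 8**
Reactants: 11 the 5,7-di-O-isopropyl biflavonoid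
Product: 12 8-[5-(5,7-dihydroxy-4-oxo-4H-chromen-2-yl)-2-methoxyphenyl]-5,7-dihydroxy-3-(4-methoxyphenyl)-4H-chromen-4-one (target)
Conditions: BCl3 (1 M in CH2Cl2, 8 equiv), CH2Cl2, −78 → 0 °C; then H2O
Reagents that add atoms: none
Why: BCl3 should cleave the secondary isopropyl aryl ethers (ionisation to the isopropyl cation and capture by chloride, helped at O5 by chelation to the C4 carbonyl) much faster than the two non-chelated aryl methyl ethers, so only the isopropyl groups are lost.

**Compound list**

1 | biochanin A, 5,7-dihydroxy-3-(4-methoxyphenyl)-4H-chromen-4-one | COc1ccc(-c2coc3cc(O)cc(O)c3c2=O)cc1 | starting material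
2 | 5,7-diisopropoxy-3-(4-methoxyphenyl)-4H-chromen-4-one | COc1ccc(-c2coc3cc(OC(C)C)cc(OC(C)C)c3c2=O)cc1 | intermediate
3 | 2',4',6'-trihydroxyacetophenone, 1-(2,4,6-trihydroxyphenyl)ethanone | CC(=O)c1c(O)cc(O)cc1O | starting material
4 | 4-(benzyloxy)benzoyl chloride | O=C(Cl)c1ccc(OCc2ccccc2)cc1 | starting material
5 | 1-[4-(benzyloxy)phenyl]-3-(2,4,6-trihydroxyphenyl)propane-1,3-dione | O=C(CC(=O)c1ccc(OCc2ccccc2)cc1)c1c(O)cc(O)cc1O | intermediate (not isolated)
6 | 2-[4-(benzyloxy)phenyl]-5,7-dihydroxy-4H-chromen-4-one | O=c1cc(-c2ccc(OCc3ccccc3)cc2)oc2cc(O)cc(O)c12 | intermediate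
7 | 2-[4-(benzyloxy)phenyl]-4-oxo-4H-chromene-5,7-diyl diacetate | CC(=O)Oc1cc(OC(C)=O)c2c(=O)cc(-c3ccc(OCc4ccccc4)cc3)oc2c1 | intermediate
8 | 2-(4-hydroxyphenyl)-4-oxo-4H-chromene-5,7-diyl diacetate | CC(=O)Oc1cc(OC(C)=O)c2c(=O)cc(-c3ccc(O)cc3)oc2c1 | intermediate
9 | 2-{3-[5,7-diisopropoxy-3-(4-methoxyphenyl)-4-oxo-4H-chromen-8-yl]-4-hydroxyphenyl}-4-oxo-4H-chromene-5,7-diyl diacetate | COc1ccc(-c2coc3c(-c4cc(-c5cc(=O)c6c(OC(C)=O)cc(OC(C)=O)cc6o5)ccc4O)c(OC(C)C)cc(OC(C)C)c3c2=O)cc1 | intermediate
10 | 2-{3-[5,7-diisopropoxy-3-(4-methoxyphenyl)-4-oxo-4H-chromen-8-yl]-4-methoxyphenyl}-4-oxo-4H-chromene-5,7-diyl diacetate | COc1ccc(-c2coc3c(-c4cc(-c5cc(=O)c6c(OC(C)=O)cc(OC(C)=O)cc6o5)ccc4OC)c(OC(C)C)cc(OC(C)C)c3c2=O)cc1 | intermediate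
11 | 8-[5-(5,7-dihydroxy-4-oxo-4H-chromen-2-yl)-2-methoxyphenyl]-5,7-diisopropoxy-3-(4-methoxyphenyl)-4H-chromen-4-one | COc1ccc(-c2coc3c(-c4cc(-c5cc(=O)c6c(O)cc(O)cc6o5)ccc4OC)c(OC(C)C)cc(OC(C)C)c3c2=O)cc1 | intermediate
12 | 8-[5-(5,7-dihydroxy-4-oxo-4H-chromen-2-yl)-2-methoxyphenyl]-5,7-dihydroxy-3-(4-methoxyphenyl)-4H-chromen-4-one | COc1ccc(-c2coc3c(-c4cc(-c5cc(=O)c6c(O)cc(O)cc6o5)ccc4OC)c(O)cc(O)c3c2=O)cc1 | target

**Step count and risks**

Total step count: 8. Longest linear sequence: 7 steps (steps 2 to 8, from 3 and 4 to 12).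

Steps most likely to fail:

1. Step 5. The excess arene 2 may be oxidised in competition with the electron-poor phenol and couple with itself. The phenoxyl radical may also be trapped through the chromone C3 or through oxygen, and the product phenol may be oxidised further. Fallback (Suzuki–Miyaura union of pre-functionalised halves): compound 2 is iodinated at C8 (N-iodosuccinimide, CF3CO2H cat., MeCN) to 8-iodo-5,7-di-O-isopropylbiochanin A F1. Compound 8 is iodinated ortho to the phenol (N-iodosuccinimide, p-toluenesulfonic acid cat., MeCN) to 3'-iodo-5,7-di-O-acetylapigenin F2. This is methylated as in step 6 to 3'-iodo-5,7-di-O-acetylacacetin F3, then borylated (B2pin2, PdCl2(dppf), KOAc, dioxane, 90 °C) to the 3'-pinacolboronate of 5,7-di-O-acetylacacetin F4. Coupling of F1 with F4 (Pd(PPh3)4, K3PO4, dioxane, 90 °C) should return to the route at 10. Any acetate lost in the coupling only anticipates step 7.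

2. Step 1. Alkylation of the hydrogen-bonded 5-OH may stall because the secondary bromide is consumed by elimination. Fallback (activate the alcohol instead of forcing the chelated phenoxide onto a secondary halide): compound 1 is alkylated only at O7 (2-bromopropane 1.2 equiv, K2CO3, DMF, 50 °C) to 7-O-isopropylbiochanin A F5. The chelated 5-OH is then etherified under Mitsunobu conditions (propan-2-ol, PPh3, diisopropyl azodicarboxylate, THF, 0 °C → rt), which should return to the route at 2.

3. Step 8. Cleavage of the non-chelated 7-isopropyl ether may be incomplete, or boron held on the freed 7-oxygen may be delivered across the biaryl axis and cleave the neighbouring 4'-methyl ether. Fallback (benzyl ethers removed by hydrogenolysis instead of a Lewis acid): compound 1 is benzylated (benzyl bromide, K2CO3, DMF, 80 °C) to 5,7-di-O-benzylbiochanin A F6. F6 is coupled with 8 under the conditions of step 5 to the benzyl-protected biaryl phenol F7, methylated as in step 6 to the benzyl-protected methyl ether diacetate F8, and deacetylated as in step 7 to the 5,7-di-O-benzyl biflavonoid F9. Hydrogenolysis of F9 (H2, Pd/C, THF/MeOH, rt) should return to the route at 12.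

**Further compounds**

F1 | step 5 | 8-iodo-5,7-diisopropoxy-3-(4-methoxyphenyl)-4H-chromen-4-one | COc1ccc(-c2coc3c(I)c(OC(C)C)cc(OC(C)C)c3c2=O)cc1
F2 | step 5 | 2-(4-hydroxy-3-iodophenyl)-4-oxo-4H-chromene-5,7-diyl diacetate | CC(=O)Oc1cc(OC(C)=O)c2c(=O)cc(-c3ccc(O)c(I)c3)oc2c1
F3 | step 5 | 2-(3-iodo-4-methoxyphenyl)-4-oxo-4H-chromene-5,7-diyl diacetate | CC(=O)Oc1cc(OC(C)=O)c2c(=O)cc(-c3ccc(OC)c(I)c3)oc2c1
F4 | step 5 | 2-[4-methoxy-3-(4,4,5,5-tetramethyl-1,3,2-dioxaborolan-2-yl)phenyl]-4-oxo-4H-chromene-5,7-diyl diacetate | CC(=O)Oc1cc(OC(C)=O)c2c(=O)cc(-c3ccc(OC)c(B4OC(C)(C)C(C)(C)O4)c3)oc2c1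
F5 | step 1 | 5-hydroxy-7-isopropoxy-3-(4-methoxyphenyl)-4H-chromen-4-one | COc1ccc(-c2coc3cc(OC(C)C)cc(O)c3c2=O)cc1
F6 | step 8 | 5,7-bis(benzyloxy)-3-(4-methoxyphenyl)-4H-chromen-4-one | COc1ccc(-c2coc3cc(OCc4ccccc4)cc(OCc4ccccc4)c3c2=O)cc1
F7 | step 8 | 2-{3-[5,7-bis(benzyloxy)-3-(4-methoxyphenyl)-4-oxo-4H-chromen-8-yl]-4-hydroxyphenyl}-4-oxo-4H-chromene-5,7-diyl diacetate | COc1ccc(-c2coc3c(-c4cc(-c5cc(=O)c6c(OC(C)=O)cc(OC(C)=O)cc6o5)ccc4O)c(OCc4ccccc4)cc(OCc4ccccc4)c3c2=O)cc1
F8 | step 8 | 2-{3-[5,7-bis(benzyloxy)-3-(4-methoxyphenyl)-4-oxo-4H-chromen-8-yl]-4-methoxyphenyl}-4-oxo-4H-chromene-5,7-diyl diacetate | COc1ccc(-c2coc3c(-c4cc(-c5cc(=O)c6c(OC(C)=O)cc(OC(C)=O)cc6o5)ccc4OC)c(OCc4ccccc4)cc(OCc4ccccc4)c3c2=O)cc1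
F9 | step 8 | 5,7-bis(benzyloxy)-8-[5-(5,7-dihydroxy-4-oxo-4H-chromen-2-yl)-2-methoxyphenyl]-3-(4-methoxyphenyl)-4H-chromen-4-one | COc1ccc(-c2coc3c(-c4cc(-c5cc(=O)c6c(O)cc(O)cc6o5)ccc4OC)c(OCc4ccccc4)cc(OCc4ccccc4)c3c2=O)cc1
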